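**Retrosynthetic overview**
1. The C5–allyl bond is made last. Ring A stays aromatic until the end. The 6-phenol is then oxidised on a chiral aryl-λ3-iodane, so that C5 (alpha to the emerging C6 ketone, normally a nucleophilic phenol ortho carbon) acts as an enolonium-type electrophile toward allyltrimethylsilane. This dearomatises ring A and sets C5.
2. The O1–C7a bond closes the dihydrofuran ring on a 4-alkylsyringol by oxidative acetoxylation, 5-exo oxa-Michael addition of the side-chain alcohol and loss of AcOH.
3. C2 and C3 are set together by dynamic-kinetic asymmetric transfer hydrogenation of a racemic 1,2-diarylpropan-1-one.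
4. The C3–C3a bond comes from palladium enolate arylation of 3,4,5-trimethoxypropiophenone with 4-bromosyringol.
5. Ring order: both benzene rings are bought, the dihydrofuran ring is formed third, and the cyclohexadienone is formed last by dearomatisation.

Assumption: both aryl building blocks, allyltrimethylsilane and the chiral iodoarene are catalogue items, and benzofuran numbering (O1, C2, C3, C3a, C4 to C7, C7a) is also used for the atoms that later become these positions.

**Step 1**
Reactants: 1 1-(3,4,5-trimethoxyphenyl)propan-1-one; 2 4-bromo-2,6-dimethoxyphenol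
Product: 3 rac-2-(4-hydroxy-3,5-dimethoxyphenyl)-1-(3,4,5-trimethoxyphenyl)propan-1-one
Conditions: Pd(OAc)2 (2 mol %), XPhos (4 mol %), NaOtBu (2.6 equiv), toluene, 80 °C; aq NH4Cl
Reagents that add atoms: none
Why: Buchwald–Hartwig-type palladium enolate alpha-arylation in which the bromophenol travels as its sodium phenoxide (unprotected bromophenols are competent partners in enolate arylation) and the tertiary alpha carbon formed cannot arylate again; the new centre is deliberately racemic because step 2 is dynamic.

**Step 2**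
Reactants: 3 rac-2-(4-hydroxy-3,5-dimethoxyphenyl)-1-(3,4,5-trimethoxyphenyl)propan-1-one
Product: 4 4-[(1S,2S)-1-hydroxy-1-(3,4,5-trimethoxyphenyl)propan-2-yl]-2,6-dimethoxyphenol
Conditions: RuCl[(S,S)-TsDPEN](p-cymene) (2 mol %), HCO2H/DBU (1:1.2), DMF, 40 °C
Reagents that add atoms: none
Why: Noyori–Ikariya asymmetric transfer hydrogenation with dynamic kinetic resolution, in which free DBU racemises 3 through its enolate faster than it is reduced, the (S,S) catalyst fixes the carbinol as 1S, and the 2S ketone is consumed faster because it is the Felkin–Anh matched enantiomer, so both centres are set at once as (1S,2S), as known for 1,2-diarylpropan-1-ones on the way to trans-2-aryl-3-methyldihydrobenzofurans.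

**Step 3**
Reactants: 4 4-[(1S,2S)-1-hydroxy-1-(3,4,5-trimethoxyphenyl)propan-2-yl]-2,6-dimethoxyphenol
Product: 7 (2S,3S)-5,7-dimethoxy-3-methyl-2-(3,4,5-trimethoxyphenyl)-2,3-dihydro-1-benzofuran-6-ol, via ortho-quinol acetate 5 (not isolated), via oxa-Michael adduct 6 (not isolated)
Conditions: PhI(OAc)2 (1.0 equiv), CH2Cl2, −78 to −20 °C; then DBU (2.5 equiv), −20 °C to rt, Ar; aq NH4Cl
Reagents that add atoms: none
Why: Hypervalent-iodine oxidative acetoxylation of a 2-methoxyphenol puts acetate on a methoxy-bearing ortho carbon (the two are equivalent), the side-chain alcohol then adds 5-exo-trig to the now electrophilic enone beta carbon C7a, and loss of AcOH rearomatises (the dearomatisation/conjugate addition/rearomatisation benzannulation known for tethered O and N nucleophiles on ortho-quinol acetates); no bond at C2 or C3 is touched, so (1S,2S) becomes the trans (2S,3S) ring.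

**Step 4**
Reactants: 8 2,2′-[(2-iodo-1,3-phenylene)bis(oxy)]bis[N-(2,4,6-trimethylphenyl)propanamide]
Product: 10 2,2′-({2-[bis(trifluoroacetoxy)-λ3-iodanyl]-1,3-phenylene}bis(oxy))bis[N-(2,4,6-trimethylphenyl)propanamide], via diacetoxy-λ3-iodane 9 (not isolated)
Conditions: AcOOH (32 % in AcOH, 1.5 equiv), CH2Cl2, rt; evaporate; CF3CO2H (5 equiv), CH2Cl2, 0 °C; evaporate to dryness, use at once
Reagents that add atoms: trifluoroacetic acid, O=C(O)C(F)(F)F
Why: Standard peracid oxidation of an iodoarene to its trivalent-iodine diacetate followed by carboxylate ligand exchange driven by evaporation of AcOH, which leaves only weakly nucleophilic trifluoroacetate on iodine and does not touch the lactamide stereocentres.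

**Step 5 (key step)**
Reactants: 7 (2S,3S)-5,7-dimethoxy-3-methyl-2-(3,4,5-trimethoxyphenyl)-2,3-dihydro-1-benzofuran-6-ol; 10 bis(trifluoroacetoxy)-λ3-iodane of the handedness that delivers the (5R) product; 11 allyltrimethylsilane
Product: 13 (2S,3S,5R)-5,7-dimethoxy-3-methyl-5-(prop-2-en-1-yl)-2-(3,4,5-trimethoxyphenyl)-3,5-dihydro-1-benzofuran-6(2H)-one, via aryloxy-λ3-iodane 12 (not isolated)
Conditions: 7 and 11 (3 equiv), 4 Å MS, CH2Cl2, −78 °C; add 10 (1.05 equiv) dropwise, −78 to −40 °C; cold aq NaHCO3; chromatography below 25 °C (8 recovered)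
Reagents that add atoms: allyltrimethylsilane (11), C=CC[Si](C)(C)C
Why: Proposed new method: ligand exchange gives 12, in which C5 (a phenol ortho carbon and the alpha carbon of the emerging C6 ketone, normally nucleophilic) becomes an enolonium-type electrophile, and the equally nucleophilic allylsilane terminus attacks this methoxy-stabilised, least hindered position (C7 is flanked by O1 and C3a is neopentyl-like) in an SN2′-type displacement of the still-bound chiral iodoarene, whose hydrogen-bonded lactamide arms shield one face so that C5 is set as R under reagent control while the remote C2 and C3 do not interfere, with trifluoroacetate removing Me3Si to finish a Hosomi–Sakurai-type event; the closest known reaction types are the racemic PhI(OCOCF3)2-mediated oxidative nucleophilic substitution of 2-alkoxyarenols by allylsilanes and silyl enol ethers at the alkoxy-bearing ortho carbon, and the Kita-type enantioselective ortho-spirolactonisation of arenols with this same C2-symmetric iodoarene.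

**Compound list**
1 | 1-(3,4,5-trimethoxyphenyl)propan-1-one | CCC(=O)c1cc(OC)c(OC)c(OC)c1 | starting material
2 | 4-bromo-2,6-dimethoxyphenol | COc1cc(Br)cc(OC)c1O | starting material
3 | rac-2-(4-hydroxy-3,5-dimethoxyphenyl)-1-(3,4,5-trimethoxyphenyl)propan-1-one | CC(C(=O)c1cc(OC)c(OC)c(OC)c1)c1cc(OC)c(O)c(OC)c1 | intermediate
4 | 4-[(1S,2S)-1-hydroxy-1-(3,4,5-trimethoxyphenyl)propan-2-yl]-2,6-dimethoxyphenol | O[C@H](c1cc(OC)c(OC)c(OC)c1)[C@H](c1cc(OC)c(O)c(OC)c1)C | intermediate
5 | 3-[(1S,2S)-1-hydroxy-1-(3,4,5-trimethoxyphenyl)propan-2-yl]-1,5-dimethoxy-6-oxocyclohexa-2,4-dien-1-yl acetate (both epimers at the acetoxy carbon) | O[C@H](c1cc(OC)c(OC)c(OC)c1)[C@H](C1=CC(OC)(OC(C)=O)C(=O)C(OC)=C1)C | intermediate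
6 | (2S,3S)-5,7-dimethoxy-3-methyl-6-oxo-2-(3,4,5-trimethoxyphenyl)-2,3,5,6,7,7a-hexahydro-1-benzofuran-5-yl acetate (mixture at C5, C7 and C7a, all erased on aromatisation) | COC1(OC(C)=O)C=C2C(C(OC)C1=O)O[C@H](c1cc(OC)c(OC)c(OC)c1)[C@H]2C | intermediate
7 | (2S,3S)-5,7-dimethoxy-3-methyl-2-(3,4,5-trimethoxyphenyl)-2,3-dihydro-1-benzofuran-6-ol | COc1cc2c(c(OC)c1O)O[C@H](c1cc(OC)c(OC)c(OC)c1)[C@H]2C | intermediate
8 | 2,2′-[(2-iodo-1,3-phenylene)bis(oxy)]bis[N-(2,4,6-trimethylphenyl)propanamide] (one enantiomer of the C2-symmetric form; its lactamide centres are written without stereodescriptors here and in 9, 10 and 12) | CC(Oc1cccc(OC(C)C(=O)Nc2c(C)cc(C)cc2C)c1I)C(=O)Nc1c(C)cc(C)cc1C | starting material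
9 | diacetoxy-λ3-iodane of 8 | CC(Oc1cccc(OC(C)C(=O)Nc2c(C)cc(C)cc2C)c1I(OC(C)=O)OC(C)=O)C(=O)Nc1c(C)cc(C)cc1C | intermediate
10 | bis(trifluoroacetoxy)-λ3-iodane of 8 | CC(Oc1cccc(OC(C)C(=O)Nc2c(C)cc(C)cc2C)c1I(OC(=O)C(F)(F)F)OC(=O)C(F)(F)F)C(=O)Nc1c(C)cc(C)cc1C | intermediate
11 | allyltrimethylsilane | C=CC[Si](C)(C)C | starting material
12 | aryloxy(trifluoroacetoxy)-λ3-iodane formed from 7 (through O6) and 10 | COc1cc2c(c(OC)c1OI(OC(=O)C(F)(F)F)c1c(OC(C)C(=O)Nc3c(C)cc(C)cc3C)cccc1OC(C)C(=O)Nc1c(C)cc(C)cc1C)O[C@H](c1cc(OC)c(OC)c(OC)c1)[C@H]2C | intermediate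
13 | (2S,3S,5R)-5,7-dimethoxy-3-methyl-5-(prop-2-en-1-yl)-2-(3,4,5-trimethoxyphenyl)-3,5-dihydro-1-benzofuran-6(2H)-one | C=CC[C@@]1(OC)C=C2C(=C(OC)C1=O)O[C@H](c1cc(OC)c(OC)c(OC)c1)[C@H]2C | target

**Total step count:** 5 (four on the main line plus the one-step preparation of oxidant 10).
**Longest linear sequence:** 4 (steps 1, 2, 3, 5).

**Steps most likely to fail:** step 5, then step 3, then step 1.

**Step 5.**
- The weak pi-nucleophile must outrun trifluoroacetate.
- C5 must win over C7 and C3a.
- Facial control by 10 is unproven, so the sense of induction must be read from the first run.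
- Because the resident centres are remote, that sense would simply follow the enantiomer of 8 chosen, and any C5 epimer is a separable diastereomer.
- Compound 13 aromatises by retro-Claisen shift if warmed.

The fallback sets out from 7 and comes back at 13 using ordinary carbonyl polarity. Oxidative demethylation of 7 with PhI(OAc)2 in MeCN/H2O gives the ortho-quinone (2S,3S)-7-methoxy-3-methyl-2-(3,4,5-trimethoxyphenyl)-2,3-dihydro-1-benzofuran-5,6-dione F1. Its C5 carbonyl is the reactive one, because the C6 carbonyl is a deactivated vinylogous ester. It accepts allyl from allylboronic acid pinacol ester under (S)-3,3′-dibromo-BINOL catalysis to give the tertiary ortho-quinol (2S,3S,5R)-5-hydroxy-7-methoxy-3-methyl-5-(prop-2-en-1-yl)-2-(3,4,5-trimethoxyphenyl)-3,5-dihydro-1-benzofuran-6(2H)-one F2. MeI/Ag2O then methylates F2 to 13.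

**Step 3.** The oxidised ring can lose the C3 proton, or fragment the C2–C3 bond, to give a para-quinone methide before the alcohol closes. That would scramble C3 or cleave the chain. The fallback sets out from 4 and comes back at 7 without any dearomatisation. NBS in MeCN at −20 °C brominates the only free position type of ring A to give 3-bromo-4-[(1S,2S)-1-hydroxy-1-(3,4,5-trimethoxyphenyl)propan-2-yl]-2,6-dimethoxyphenol F3. CuI, 1,10-phenanthroline and Cs2CO3 in toluene at 110 °C then close the ring by Ullmann-type intramolecular C–O coupling, with retention at C2.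

**Step 1.** The electron-rich phenoxide bromide may add too slowly to zerovalent palladium. The fallback sets out from 1 and comes back at 3 with the roles of the partners exchanged. CuBr2 in refluxing EtOAc gives rac-2-bromo-1-(3,4,5-trimethoxyphenyl)propan-1-one F4. This is coupled with commercial 2,6-dimethoxy-4-(4,4,5,5-tetramethyl-1,3,2-dioxaborolan-2-yl)phenol under Ni(PPh3)4 and K3PO4 in toluene at 80 °C (Suzuki-type arylation of an alpha-halo ketone).

**Further compounds**
F1 | step 5 | (2S,3S)-7-methoxy-3-methyl-2-(3,4,5-trimethoxyphenyl)-2,3-dihydro-1-benzofuran-5,6-dione | O=C1C=C2C(=C(OC)C1=O)O[C@H](c1cc(OC)c(OC)c(OC)c1)[C@H]2C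
F2 | step 5 | (2S,3S,5R)-5-hydroxy-7-methoxy-3-methyl-5-(prop-2-en-1-yl)-2-(3,4,5-trimethoxyphenyl)-3,5-dihydro-1-benzofuran-6(2H)-one | C=CC[C@@]1(O)C=C2C(=C(OC)C1=O)O[C@H](c1cc(OC)c(OC)c(OC)c1)[C@H]2C
F3 | step 3 | 3-bromo-4-[(1S,2S)-1-hydroxy-1-(3,4,5-trimethoxyphenyl)propan-2-yl]-2,6-dimethoxyphenol | O[C@H](c1cc(OC)c(OC)c(OC)c1)[C@H](c1cc(OC)c(O)c(OC)c1Br)C
F4 | step 1 | rac-2-bromo-1-(3,4,5-trimethoxyphenyl)propan-1-one | CC(Br)C(=O)c1cc(OC)c(OC)c(OC)c1
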